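**Retrosynthetic overview**
- The target is the 2,3-trans-3,4-cis flavan-3,4-diol 3-O-gallate; it is unmasked by neutral deallylation, after reduction of the C4 ketone (sets C4, re-sets C3) and galloylation of O3.
- Key disconnection: ring C is closed by joining O1–C8a and C2–C3 in a formal [4+2] of an aryl aldehyde (C2=O1, ring B) with an α-hydroxy 2-fluoroaryl ketone (C3–C4–C4a–C8a, ring A).
- Enabling feature: the C4 carbonyl of ring C sits between C3 (enolisable, carrying the O3 hydroxyl that chelates zinc) and C4a–C8a of ring A. With fluorine on C8a the aryl ketone is a vinylogous acyl fluoride, so one carbonyl makes C3 nucleophilic and C8a electrophilic.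
- Ring order: ring A, ring B and the galloyl ring are bought as arenes; ring C is the only ring formed (step 5).
- All seven phenols are carried as allyl ethers, because the C4 benzylic alcohol of a 5,7-dioxygenated flavan-3,4-diol would not survive hydrogenolysis or acid.

Key step: step 5

Remark: flavan numbering (O1, C2, C3, C4, C4a, C5 to C8, C8a) is kept for all intermediates; the facial sense of the zinc–ProPhenol aldol toward this aryl aldehyde is to be established on the first run.

**Step 1**
Reactants: 1 5-fluorobenzene-1,3-diol (5-fluororesorcinol)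
Product: 2 1,3-bis(allyloxy)-5-fluorobenzene
Conditions: allyl bromide (2.4 equiv), K2CO3 (3 equiv), DMF, 50 °C
Reagents that add atoms: allyl bromide (two molecules are consumed per molecule of 1), C=CCBr.C=CCBr
Why: Twofold Williamson O-alkylation in which each phenoxide displaces bromide from one molecule of allyl bromide by SN2; the C–F bond is inert to carbonate.

**Step 2**
Reactants: 2 1,3-bis(allyloxy)-5-fluorobenzene
Product: 3 1,5-bis(allyloxy)-2-bromo-3-fluorobenzene
Conditions: NBS (1.0 equiv), MeCN, 0 °C → rt, dark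
Reagents that add atoms: N-bromosuccinimide, O=C1CCC(=O)N1Br
Why: Electrophilic aromatic bromination should go to the position para to one allyloxy group and ortho to the other (next to fluorine), which is more reactive and less hindered than the position between the two ethers, as in 1,3-dialkoxybenzenes.

**Step 3**
Reactants: 3 1,5-bis(allyloxy)-2-bromo-3-fluorobenzene; 4 2,2-dimethyl-1,3-dioxolan-4-one
Product: 6 1-[2,4-bis(allyloxy)-6-fluorophenyl]-2-hydroxyethan-1-one, via arylmagnesium chloride 5 (not isolated)
Conditions: i-PrMgCl·LiCl (1.1 equiv), THF, −15 °C; 4 (1.2 equiv), −15 → 0 °C; then 1 M HCl, rt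
Reagents that add atoms: none
Why: Bromine–magnesium exchange (fast next to fluorine, and cold enough to avoid aryne formation) followed by acylation of the aryl Grignard reagent by the acetonide-masked glycolic acid 4, whose tetrahedral magnesium hemiketal should persist until the acid work-up releases acetone and the α-hydroxy ketone.

**Step 4**
Reactants: 7 3,4-dihydroxybenzaldehyde
Product: 8 3,4-bis(allyloxy)benzaldehyde
Conditions: allyl bromide (2.4 equiv), K2CO3 (3 equiv), DMF, 60 °C
Reagents that add atoms: allyl bromide (two molecules are consumed per molecule of 7), C=CCBr.C=CCBr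
Why: Twofold Williamson O-alkylation of the catechol, one molecule of allyl bromide per hydroxyl; the aldehyde is untouched.

**Step 5**
Reactants: 6 1-[2,4-bis(allyloxy)-6-fluorophenyl]-2-hydroxyethan-1-one; 8 3,4-bis(allyloxy)benzaldehyde
Product: 10 (2R,3S)-5,7-bis(allyloxy)-2-[3,4-bis(allyloxy)phenyl]-3-hydroxy-2,3-dihydro-4H-chromen-4-one (2,3-cis), via syn-diol 9 (not isolated)
Conditions: Et2Zn (20 mol%), ProPhenol (10 mol%, enantiomer chosen for the 2R configuration of 10), 4 Å MS, THF, −20 °C; then KN(SiMe3)2 (2.6 equiv), −78 → −10 °C; AcOH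
Reagents that add atoms: none
Why: Proposed new method: the dinuclear zinc–ProPhenol complex turns 6 into a chelated (Z)-enediolate (C3 oxygen and C4 oxygen on zinc) that adds through a closed transition state to one face of aldehyde 8, and the syn-diol 9 is then deprotonated twice so that its C2 alkoxide attacks C8a of ring A, which is ortho to the C4 carbonyl and therefore a vinylogous acyl fluoride, with loss of fluoride (addition–elimination through a Meisenheimer adduct). The closest known reaction types are the direct zinc-catalysed asymmetric aldol of α-hydroxy aryl ketones and the tandem aldol–SNAr annulation of activated 2-fluoroaryl ketones; joining them in one pot on an α-hydroxy ketone and closing the ring through a dialkoxide has not been shown. Ring C closes by 6-exo-trig intramolecular SNAr at C8a, with the C4 carbonyl kept coplanar with ring A so that it stabilises the adduct. C2 is set by the ligand (face of the aldehyde), C3 by the enediolate geometry (syn aldol, hence 2,3-cis), and C3 is later re-set in step 9. The step needs ring closure to outrun retro-aldol cleavage, dehydration and five-membered closure through the C3 oxygen: the C3 alkoxide next to the carbonyl makes the enediolate that retro-aldol would expel or that C3 deprotonation would form a dianion, which disfavours both, and a C3 oxygen can only reach C8a if the C4 carbonyl twists out of conjugation and so switches off its own activation. The ortho allyloxy group at C5 is a far poorer nucleofuge than fluoride, which secures the site of substitution.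

**Step 6**
Reactants: 11 methyl 3,4,5-trihydroxybenzoate (methyl gallate)
Product: 12 methyl 3,4,5-tris(allyloxy)benzoate
Conditions: allyl bromide (3.6 equiv), K2CO3 (4.5 equiv), DMF, 60 °C
Reagents that add atoms: allyl bromide (three molecules are consumed per molecule of 11), C=CCBr.C=CCBr.C=CCBr
Why: Threefold Williamson O-alkylation of the pyrogallol hydroxyls, one molecule of allyl bromide per hydroxyl.

**Step 7**
Reactants: 12 methyl 3,4,5-tris(allyloxy)benzoate
Product: 13 3,4,5-tris(allyloxy)benzoic acid
Conditions: LiOH, THF/MeOH/H2O, 50 °C; then 1 M HCl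
Reagents that add atoms: lithium hydroxide (hydroxide oxygen of the acid), [Li+].[OH-]
Why: Saponification of the methyl ester; aryl allyl ethers are stable to hydroxide.

**Step 8**
Reactants: 10 (2R,3S)-5,7-bis(allyloxy)-2-[3,4-bis(allyloxy)phenyl]-3-hydroxy-2,3-dihydro-4H-chromen-4-one; 13 3,4,5-tris(allyloxy)benzoic acid
Product: 14 (2R,3S)-5,7-bis(allyloxy)-2-[3,4-bis(allyloxy)phenyl]-4-oxo-3,4-dihydro-2H-chromen-3-yl 3,4,5-tris(allyloxy)benzoate (2,3-cis)
Conditions: DCC, DMAP (0.2 equiv), CH2Cl2, 0 °C → rt
Reagents that add atoms: none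
Why: Steglich esterification of the α-ketol hydroxyl places the galloyl group on O3 before O4 exists, so no diol differentiation is needed; any C3 epimerisation here is harmless because step 9 re-sets C3.

**Step 9**
Reactants: 14 (2R,3S)-5,7-bis(allyloxy)-2-[3,4-bis(allyloxy)phenyl]-4-oxo-3,4-dihydro-2H-chromen-3-yl 3,4,5-tris(allyloxy)benzoate
Product: 16 (2R,3S,4S)-5,7-bis(allyloxy)-2-[3,4-bis(allyloxy)phenyl]-4-hydroxy-3,4-dihydro-2H-chromen-3-yl 3,4,5-tris(allyloxy)benzoate, via trans-ester 15 (not isolated)
Conditions: RuCl[(R,R)-TsDPEN](p-cymene) (3 mol%), HCO2H/Et3N (2:3), DMF, 40 °C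
Reagents that add atoms: none
Why: Noyori–Ikariya asymmetric transfer hydrogenation with dynamic kinetic resolution, as known for 3-substituted chroman-4-ones: amine-mediated enolisation interconverts 14 and 15 at C3, and the (R,R) catalyst should deliver hydride to the α face of C4 only in the 2,3-trans ester 15 (anti to the C3 ester, whereas in 14 this face is blocked by the axial ester), giving the 3,4-cis alcohol with 3S and 4S configuration while C2 is untouched.

**Step 10**
Reactants: 16 (2R,3S,4S)-5,7-bis(allyloxy)-2-[3,4-bis(allyloxy)phenyl]-4-hydroxy-3,4-dihydro-2H-chromen-3-yl 3,4,5-tris(allyloxy)benzoate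
Product: 17 (2R,3S,4S)-2-(3,4-dihydroxyphenyl)-4,5,7-trihydroxy-3,4-dihydro-2H-chromen-3-yl 3,4,5-trihydroxybenzoate (target)
Conditions: Pd(PPh3)4 (10 mol%), N-methylaniline (14 equiv), THF, rt, Ar, dark
Reagents that add atoms: none
Why: Tsuji–Trost deallylation, in which zerovalent palladium ionises each aryl allyl ether and N-methylaniline takes up the allyl group under neutral, non-reductive conditions that should spare the labile C4 benzylic alcohol, the ester and all three stereocentres.

**Compound list**
1 | 5-fluorobenzene-1,3-diol | Oc1cc(O)cc(F)c1 | starting material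
2 | 1,3-bis(allyloxy)-5-fluorobenzene | Fc1cc(OCC=C)cc(OCC=C)c1 | intermediate
3 | 1,5-bis(allyloxy)-2-bromo-3-fluorobenzene | Fc1cc(OCC=C)cc(OCC=C)c1Br | intermediate
4 | 2,2-dimethyl-1,3-dioxolan-4-one | CC1(C)OCC(=O)O1 | starting material
5 | [2,4-bis(allyloxy)-6-fluorophenyl]magnesium chloride | Cl[Mg]c1c(F)cc(OCC=C)cc1OCC=C | intermediate
6 | 1-[2,4-bis(allyloxy)-6-fluorophenyl]-2-hydroxyethan-1-one | O=C(CO)c1c(F)cc(OCC=C)cc1OCC=C | intermediate
7 | 3,4-dihydroxybenzaldehyde | O=Cc1ccc(O)c(O)c1 | starting material
8 | 3,4-bis(allyloxy)benzaldehyde | O=Cc1ccc(OCC=C)c(OCC=C)c1 | intermediate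
9 | (2S,3R)-1-[2,4-bis(allyloxy)-6-fluorophenyl]-3-[3,4-bis(allyloxy)phenyl]-2,3-dihydroxypropan-1-one (syn-diol) | O=C(c1c(F)cc(OCC=C)cc1OCC=C)[C@@H](O)[C@H](O)c1ccc(OCC=C)c(OCC=C)c1 | intermediate
10 | (2R,3S)-5,7-bis(allyloxy)-2-[3,4-bis(allyloxy)phenyl]-3-hydroxy-2,3-dihydro-4H-chromen-4-one | O[C@H]1[C@@H](c2ccc(OCC=C)c(OCC=C)c2)Oc2cc(OCC=C)cc(OCC=C)c2C1=O | intermediate
11 | methyl 3,4,5-trihydroxybenzoate | COC(=O)c1cc(O)c(O)c(O)c1 | starting material
12 | methyl 3,4,5-tris(allyloxy)benzoate | COC(=O)c1cc(OCC=C)c(OCC=C)c(OCC=C)c1 | intermediate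
13 | 3,4,5-tris(allyloxy)benzoic acid | OC(=O)c1cc(OCC=C)c(OCC=C)c(OCC=C)c1 | intermediate
14 | (2R,3S)-5,7-bis(allyloxy)-2-[3,4-bis(allyloxy)phenyl]-4-oxo-3,4-dihydro-2H-chromen-3-yl 3,4,5-tris(allyloxy)benzoate | O=C(O[C@H]1[C@@H](c2ccc(OCC=C)c(OCC=C)c2)Oc2cc(OCC=C)cc(OCC=C)c2C1=O)c1cc(OCC=C)c(OCC=C)c(OCC=C)c1 | intermediate
15 | (2R,3R)-5,7-bis(allyloxy)-2-[3,4-bis(allyloxy)phenyl]-4-oxo-3,4-dihydro-2H-chromen-3-yl 3,4,5-tris(allyloxy)benzoate | O=C(O[C@@H]1[C@@H](c2ccc(OCC=C)c(OCC=C)c2)Oc2cc(OCC=C)cc(OCC=C)c2C1=O)c1cc(OCC=C)c(OCC=C)c(OCC=C)c1 | intermediate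
16 | (2R,3S,4S)-5,7-bis(allyloxy)-2-[3,4-bis(allyloxy)phenyl]-4-hydroxy-3,4-dihydro-2H-chromen-3-yl 3,4,5-tris(allyloxy)benzoate | O=C(O[C@@H]1[C@@H](c2ccc(OCC=C)c(OCC=C)c2)Oc2cc(OCC=C)cc(OCC=C)c2[C@@H]1O)c1cc(OCC=C)c(OCC=C)c(OCC=C)c1 | intermediate
17 | (2R,3S,4S)-2-(3,4-dihydroxyphenyl)-4,5,7-trihydroxy-3,4-dihydro-2H-chromen-3-yl 3,4,5-trihydroxybenzoate | O=C(O[C@@H]1[C@@H](c2ccc(O)c(O)c2)Oc2cc(O)cc(O)c2[C@@H]1O)c1cc(O)c(O)c(O)c1 | target

**Step count**
Total steps: 10. Longest linear sequence: 7 (steps 1, 2, 3, 5, 8, 9, 10).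

**Steps most likely to fail**

1. Step 5 (proposed new method). The zinc aldol with an electron-rich aryl aldehyde may be slow or reversible. After deprotonation, retro-aldol cleavage may compete with ring closure and erode the enantiomeric purity at C2. Closure through the C3 oxygen to a five-membered ring is a further possible leak. Fallback (known chemistry, ring C closed instead at O1–C2): it sets out from aldehyde 8 and comes back at ester 15. Commercial 2',4',6'-trihydroxyacetophenone is bis-allylated with allyl bromide (K2CO3, acetone; the chelated ortho hydroxyl stays free) to 1-[2,4-bis(allyloxy)-6-hydroxyphenyl]ethan-1-one F1. This is protected (MOMCl, i-Pr2NEt, CH2Cl2) as 1-[2,4-bis(allyloxy)-6-(methoxymethoxy)phenyl]ethan-1-one F2. Claisen–Schmidt condensation with 8 (KOH, EtOH) should give (E)-3-[3,4-bis(allyloxy)phenyl]-1-[2,4-bis(allyloxy)-6-(methoxymethoxy)phenyl]prop-2-en-1-one F3. Juliá–Colonna epoxidation (poly-L-leucine, urea–H2O2, DBU, THF) should give [(2R,3S)-3-[3,4-bis(allyloxy)phenyl]oxiran-2-yl][2,4-bis(allyloxy)-6-(methoxymethoxy)phenyl]methanone F4. HCl in MeOH then removes the methoxymethyl group and the freed phenol opens the epoxide at the benzylic carbon with inversion (6-endo), giving (2R,3R)-5,7-bis(allyloxy)-2-[3,4-bis(allyloxy)phenyl]-3-hydroxy-2,3-dihydro-4H-chromen-4-one F5. Steglich esterification of F5 with 13 gives 15, which enters step 9 without any need for epimerisation.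

2. Step 9. Epimerisation at C3 may be slower than mismatched reduction of the cis ester, which would lower the diastereoselectivity; migration of the galloyl group from O3 to the new O4 under the amine is a second risk. Fallback: it sets out from 14 and comes back at 16, and separates the two events. C3 is first equilibrated (DBU, 0.1 equiv, toluene, rt); 15 is separated and 14 recycled. Compound 15 is then reduced under substrate control with LiBH(s-Bu)3 (THF, −78 °C, cold AcOH quench), where equatorial attack of the bulky hydride should give the pseudo-axial C4 hydroxyl cis to the equatorial C3 ester. No new compound is made.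

3. Step 10. Removal of seven allyl groups may stall, or the C4 hydroxyl of the freed phloroglucinol-type flavan-3,4-diol may ionise during the reaction and be lost by capture or self-condensation. Fallback: it sets out from 15 (isolated as in the fallback to step 9) and comes back at 17, with the order of events reversed. The allyl groups are removed at the robust ketone stage (Pd(PPh3)4, N-methylaniline, THF, rt) to give (2R,3R)-2-(3,4-dihydroxyphenyl)-5,7-dihydroxy-4-oxo-3,4-dihydro-2H-chromen-3-yl 3,4,5-trihydroxybenzoate (taxifolin 3-O-gallate) F6. The unprotected ketone is then reduced last by asymmetric transfer hydrogenation (RuCl[(R,R)-TsDPEN](p-cymene), HCO2Na, H2O/MeOH, near-neutral pH, 30 °C), following the classical access to leuco compounds by reduction of free dihydroflavonols.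

**Further compounds**
F1 | step 5 | 1-[2,4-bis(allyloxy)-6-hydroxyphenyl]ethan-1-one | CC(=O)c1c(O)cc(OCC=C)cc1OCC=C
F2 | step 5 | 1-[2,4-bis(allyloxy)-6-(methoxymethoxy)phenyl]ethan-1-one | CC(=O)c1c(OCOC)cc(OCC=C)cc1OCC=C
F3 | step 5 | (E)-3-[3,4-bis(allyloxy)phenyl]-1-[2,4-bis(allyloxy)-6-(methoxymethoxy)phenyl]prop-2-en-1-one | O=C(/C=C/c1ccc(OCC=C)c(OCC=C)c1)c1c(OCOC)cc(OCC=C)cc1OCC=C
F4 | step 5 | [(2R,3S)-3-[3,4-bis(allyloxy)phenyl]oxiran-2-yl][2,4-bis(allyloxy)-6-(methoxymethoxy)phenyl]methanone | O=C(c1c(OCOC)cc(OCC=C)cc1OCC=C)[C@@H]1O[C@H]1c1ccc(OCC=C)c(OCC=C)c1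
F5 | step 5 | (2R,3R)-5,7-bis(allyloxy)-2-[3,4-bis(allyloxy)phenyl]-3-hydroxy-2,3-dihydro-4H-chromen-4-one | O[C@@H]1[C@@H](c2ccc(OCC=C)c(OCC=C)c2)Oc2cc(OCC=C)cc(OCC=C)c2C1=O
F0 | step 9 | none | none
F6 | step 10 | (2R,3R)-2-(3,4-dihydroxyphenyl)-5,7-dihydroxy-4-oxo-3,4-dihydro-2H-chromen-3-yl 3,4,5-trihydroxybenzoate | O=C(O[C@@H]1[C@@H](c2ccc(O)c(O)c2)Oc2cc(O)cc(O)c2C1=O)c1cc(O)c(O)c(O)c1
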